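Ring B of the aryltetralin is cut at C2–C3 and C1–C8a. The C1–C2 bond is treated as the former alkene of a sinapyl-type styrene, and C8a–C4a–C4–C3 comes from one ring A partner that carries a C3 bromide α to an ester and a C8a aryl bromide. A chiral nickel catalyst with manganese adds these two carbons across the alkene, closing the six-membered ring B and creating C1, C2 and C3 in one operation. The precursors are racemic methyl 2-bromo-3-(2-bromoaryl)propanoate 8 and the O-benzylated (E)-cinnamyl benzyl ether 11, both made from syringaldehyde. C3 is then equilibrated, the ester reduced and the three benzyl ethers removed.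

Key step: step 9

Remark: locants follow tetralin numbering with the aryl-bearing carbon as C1 (C9' on C2, C9 on C3); the sense of induction of the chiral ligand cannot be predicted, so the ligand antipode that gives (1S) is assumed to be chosen after a first trial.

Step 1  
Reactants: 1 syringaldehyde (4-hydroxy-3,5-dimethoxybenzaldehyde)  
Product: 2 4-(benzyloxy)-3,5-dimethoxybenzaldehyde  
Conditions: BnBr, K2CO3, DMF, 60 °C  
Reagents that add atoms: benzyl bromide, BrCc1ccccc1  
Why: Williamson ether synthesis, in which the phenoxide formed by K2CO3 is alkylated by benzyl bromide; the benzyl ether is inert to all later steps and leaves only in the final hydrogenolysis.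

Step 2  
Reactants: 2 4-(benzyloxy)-3,5-dimethoxybenzaldehyde  
Product: 3 4-(benzyloxy)-2-bromo-3,5-dimethoxybenzaldehyde  
Conditions: NBS (1.05 equiv), MeCN, 25–50 °C, dark  
Reagents that add atoms: N-bromosuccinimide, O=C1CCC(=O)N1Br  
Why: Electrophilic aromatic bromination; the two free ring positions are equivalent, each ortho to one methoxy group and para to the other, so a single monobromide should form, and a second bromination is slowed by the aldehyde and the first bromine.

Step 3  
Reactants: 3 4-(benzyloxy)-2-bromo-3,5-dimethoxybenzaldehyde; 4 trimethyl phosphonoacetate  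
Product: 5 methyl (E)-3-[4-(benzyloxy)-2-bromo-3,5-dimethoxyphenyl]prop-2-enoate  
Conditions: NaH, THF, 0 °C to rt  
Reagents that add atoms: none  
Why: Horner–Wadsworth–Emmons olefination of an aryl aldehyde with a stabilised phosphonate anion, which should give the (E)-cinnamate.

Step 4  
Reactants: 5 methyl (E)-3-[4-(benzyloxy)-2-bromo-3,5-dimethoxyphenyl]prop-2-enoate  
Product: 6 methyl 3-[4-(benzyloxy)-2-bromo-3,5-dimethoxyphenyl]propanoate  
Conditions: H2 (4 bar), RhCl(PPh3)3 (5 mol%), THF/MeOH, 40 °C  
Reagents that add atoms: none  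
Why: Homogeneous hydrogenation with RhCl(PPh3)3 saturates the conjugated disubstituted alkene and, unlike Pd/C, leaves the aryl bromide and the benzyl ether untouched.

Step 5  
Reactants: 6 methyl 3-[4-(benzyloxy)-2-bromo-3,5-dimethoxyphenyl]propanoate  
Product: 8 methyl 2-bromo-3-[4-(benzyloxy)-2-bromo-3,5-dimethoxyphenyl]propanoate (racemic), via trimethylsilyl ketene acetal 7 (not isolated)  
Conditions: LiN(iPr)2, Me3SiCl, THF, −78 °C; then NBS, −78 to 0 °C  
Reagents that add atoms: N-bromosuccinimide, O=C1CCC(=O)N1Br; chlorotrimethylsilane, C[Si](C)(C)Cl (its silyl group stays in 7 only)  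
Why: Electrophilic α-bromination of an ester through its silyl ketene acetal; because the enolate is trapped as 7 before NBS is added, the α-bromo ester never meets base, which disfavours a second bromination and loss of HBr to the cinnamate.

Step 6  
Reactants: 2 4-(benzyloxy)-3,5-dimethoxybenzaldehyde; 4 trimethyl phosphonoacetate  
Product: 9 methyl (E)-3-[4-(benzyloxy)-3,5-dimethoxyphenyl]prop-2-enoate  
Conditions: NaH, THF, 0 °C to rt  
Reagents that add atoms: none  
Why: Horner–Wadsworth–Emmons olefination, which should give the (E)-cinnamate.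

Step 7  
Reactants: 9 methyl (E)-3-[4-(benzyloxy)-3,5-dimethoxyphenyl]prop-2-enoate  
Product: 10 (E)-3-[4-(benzyloxy)-3,5-dimethoxyphenyl]prop-2-en-1-ol  
Conditions: iBu2AlH (2.5 equiv), CH2Cl2, −78 to 0 °C; aqueous potassium sodium tartrate  
Reagents that add atoms: none  
Why: Hydride 1,2-reduction of an α,β-unsaturated ester by iBu2AlH, which gives the allylic alcohol and leaves the alkene and its E geometry intact.

Step 8  
Reactants: 10 (E)-3-[4-(benzyloxy)-3,5-dimethoxyphenyl]prop-2-en-1-ol  
Product: 11 2-(benzyloxy)-5-[(E)-3-(benzyloxy)prop-1-enyl]-1,3-dimethoxybenzene  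
Conditions: NaH, BnBr, Bu4NI (cat.), THF/DMF, 0 °C to rt  
Reagents that add atoms: benzyl bromide, BrCc1ccccc1  
Why: Williamson ether synthesis on the primary allylic alkoxide; a benzyl ether is chosen so that all three protecting groups fall in one final operation.

Step 9  
Reactants: 8 methyl 2-bromo-3-[4-(benzyloxy)-2-bromo-3,5-dimethoxyphenyl]propanoate (racemic); 11 2-(benzyloxy)-5-[(E)-3-(benzyloxy)prop-1-enyl]-1,3-dimethoxybenzene  
Product: 12 methyl (1S,2R)-7-(benzyloxy)-1-[4-(benzyloxy)-3,5-dimethoxyphenyl]-2-[(benzyloxy)methyl]-6,8-dimethoxy-1,2,3,4-tetrahydronaphthalene-3-carboxylate (mixture of C3 epimers)  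
Conditions: NiBr2(dme) (10 mol%), (4S,4'S)-4,4'-diisopropyl-2,2'-bi(2-oxazoline) (12 mol%), Mn powder (3 equiv), DMA, 20 °C; 8 added over 8 h to 11 (2 equiv)  
Reagents that add atoms: none  
Why: Proposed new method: low-valent nickel abstracts bromine from the α-bromo ester of 8 and the electrophilic C3 radical adds to C2 of the electron-rich styrene 11 (C2–C3 bond), giving the benzylic C1 radical; nickel captures it, inserts into the adjacent C8a–Br bond (or already carries the C8a aryl) and, from trivalent nickel, reductively eliminates the C1–C8a bond, while manganese returns divalent nickel to the zerovalent state. The closest known reaction type is the nickel-catalysed enantioselective reductive 1,2-alkyl-arylation of vinylarenes with an alkyl halide and an aryl halide; untested are the placing of both halides on one partner and the use of a 1,2-disubstituted styrene. Ring B closes in the C1–C8a reductive elimination from a seven-membered benzyl(aryl)nickelacycle, which contracts to the six-membered carbocycle (formal [4+2] of C8a–C4a–C4–C3 with C1=C2). C1 is set by the chiral ligand on nickel during radical capture and reductive elimination; C2 is created earlier, in the uncatalysed radical addition, as both antipodes, so the catalyst can only select: the (2R) radical closes to the 1,2-trans ring with C9' pseudo-equatorial, the (2S) radical is mismatched and should end as a 1,2-cis diastereomer that is removed by chromatography; C3 is not controlled and is left to step 10. The step needs attack at C2 and not C1 (secured by benzylic stabilisation and the polarity match of an α-ester radical with a trialkoxystyrene), alkene addition before aryl–alkyl coupling (the intramolecular coupling would give a strained benzocyclobutene, the intermolecular one is held back by adding 8 slowly to excess 11) and no direct metal insertion into the C–Br bond α to the ester (manganese, not zinc, as reductant, since zinc would form a Reformatsky reagent).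

Step 10  
Reactants: 12 methyl (1S,2R)-7-(benzyloxy)-1-[4-(benzyloxy)-3,5-dimethoxyphenyl]-2-[(benzyloxy)methyl]-6,8-dimethoxy-1,2,3,4-tetrahydronaphthalene-3-carboxylate (mixture of C3 epimers)  
Product: 13 methyl (1S,2R,3R)-7-(benzyloxy)-1-[4-(benzyloxy)-3,5-dimethoxyphenyl]-2-[(benzyloxy)methyl]-6,8-dimethoxy-1,2,3,4-tetrahydronaphthalene-3-carboxylate (all-trans)  
Conditions: NaOMe (0.2 equiv), MeOH/THF, 50 °C  
Reagents that add atoms: none  
Why: Base-mediated epimerisation through the ester enolate under thermodynamic control; only C3 is acidic, and the 2,3-trans epimer, in which the ester and the benzyloxymethyl group can both lie equatorial on the half-chair, should prevail, with C1 and C2 untouched.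

Step 11  
Reactants: 13 methyl (1S,2R,3R)-7-(benzyloxy)-1-[4-(benzyloxy)-3,5-dimethoxyphenyl]-2-[(benzyloxy)methyl]-6,8-dimethoxy-1,2,3,4-tetrahydronaphthalene-3-carboxylate  
Product: 14 [(1S,2R,3R)-7-(benzyloxy)-1-[4-(benzyloxy)-3,5-dimethoxyphenyl]-2-[(benzyloxy)methyl]-6,8-dimethoxy-1,2,3,4-tetrahydronaphthalen-3-yl]methanol  
Conditions: LiAlH4, THF, 0 °C to rt; aqueous NaOH work-up  
Reagents that add atoms: none  
Why: Hydride reduction of the ester to the primary alcohol, which removes the only epimerisable centre and leaves the benzyl ethers intact.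

Step 12  
Reactants: 14 [(1S,2R,3R)-7-(benzyloxy)-1-[4-(benzyloxy)-3,5-dimethoxyphenyl]-2-[(benzyloxy)methyl]-6,8-dimethoxy-1,2,3,4-tetrahydronaphthalen-3-yl]methanol  
Product: 15 (1S,2R,3R)-7-hydroxy-1-(4-hydroxy-3,5-dimethoxyphenyl)-2,3-bis(hydroxymethyl)-6,8-dimethoxy-1,2,3,4-tetrahydronaphthalene (CNP0153696.1)  
Conditions: H2 (1 atm), Pd/C (10 wt%), EtOAc/MeOH, rt  
Reagents that add atoms: none  
Why: Catalytic hydrogenolysis cleaves the two aryl benzyl ethers and the primary alkyl benzyl ether, while the diarylmethine C1–H bond and the ring B C–C bonds are inert to Pd/C at room temperature.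

Compound list  
1 | syringaldehyde (4-hydroxy-3,5-dimethoxybenzaldehyde) | COc1cc(C=O)cc(OC)c1O | starting material  
2 | 4-(benzyloxy)-3,5-dimethoxybenzaldehyde | COc1cc(C=O)cc(OC)c1OCc1ccccc1 | intermediate  
3 | 4-(benzyloxy)-2-bromo-3,5-dimethoxybenzaldehyde | COc1cc(C=O)c(Br)c(OC)c1OCc1ccccc1 | intermediate  
4 | trimethyl phosphonoacetate | COC(=O)CP(=O)(OC)OC | starting material  
5 | methyl (E)-3-[4-(benzyloxy)-2-bromo-3,5-dimethoxyphenyl]prop-2-enoate | COC(=O)/C=C/c1cc(OC)c(OCc2ccccc2)c(OC)c1Br | intermediate  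
6 | methyl 3-[4-(benzyloxy)-2-bromo-3,5-dimethoxyphenyl]propanoate | COC(=O)CCc1cc(OC)c(OCc2ccccc2)c(OC)c1Br | intermediate  
7 | trimethylsilyl ketene acetal of 6 (1-methoxy-1-(trimethylsilyloxy)prop-1-ene bearing the 4-(benzyloxy)-2-bromo-3,5-dimethoxyphenyl group on C3, E/Z mixture) | COC(O[Si](C)(C)C)=CCc1cc(OC)c(OCc2ccccc2)c(OC)c1Br | intermediate (not isolated)  
8 | methyl 2-bromo-3-[4-(benzyloxy)-2-bromo-3,5-dimethoxyphenyl]propanoate (racemic) | COC(=O)C(Br)Cc1cc(OC)c(OCc2ccccc2)c(OC)c1Br | intermediate  
9 | methyl (E)-3-[4-(benzyloxy)-3,5-dimethoxyphenyl]prop-2-enoate | COC(=O)/C=C/c1cc(OC)c(OCc2ccccc2)c(OC)c1 | intermediate  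
10 | (E)-3-[4-(benzyloxy)-3,5-dimethoxyphenyl]prop-2-en-1-ol | OC/C=C/c1cc(OC)c(OCc2ccccc2)c(OC)c1 | intermediate  
11 | 2-(benzyloxy)-5-[(E)-3-(benzyloxy)prop-1-enyl]-1,3-dimethoxybenzene | COc1cc(/C=C/COCc2ccccc2)cc(OC)c1OCc1ccccc1 | intermediate  
12 | methyl (1S,2R)-7-(benzyloxy)-1-[4-(benzyloxy)-3,5-dimethoxyphenyl]-2-[(benzyloxy)methyl]-6,8-dimethoxy-1,2,3,4-tetrahydronaphthalene-3-carboxylate, mixture of C3 epimers | COC(=O)C1Cc2cc(OC)c(OCc3ccccc3)c(OC)c2[C@H](c2cc(OC)c(OCc3ccccc3)c(OC)c2)[C@H]1COCc1ccccc1 | intermediate  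
13 | methyl (1S,2R,3R)-7-(benzyloxy)-1-[4-(benzyloxy)-3,5-dimethoxyphenyl]-2-[(benzyloxy)methyl]-6,8-dimethoxy-1,2,3,4-tetrahydronaphthalene-3-carboxylate (all-trans) | COC(=O)[C@@H]1Cc2cc(OC)c(OCc3ccccc3)c(OC)c2[C@H](c2cc(OC)c(OCc3ccccc3)c(OC)c2)[C@H]1COCc1ccccc1 | intermediate  
14 | [(1S,2R,3R)-7-(benzyloxy)-1-[4-(benzyloxy)-3,5-dimethoxyphenyl]-2-[(benzyloxy)methyl]-6,8-dimethoxy-1,2,3,4-tetrahydronaphthalen-3-yl]methanol | OC[C@@H]1Cc2cc(OC)c(OCc3ccccc3)c(OC)c2[C@H](c2cc(OC)c(OCc3ccccc3)c(OC)c2)[C@H]1COCc1ccccc1 | intermediate  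
15 | (1S,2R,3R)-7-hydroxy-1-(4-hydroxy-3,5-dimethoxyphenyl)-2,3-bis(hydroxymethyl)-6,8-dimethoxy-1,2,3,4-tetrahydronaphthalene (CNP0153696.1) | COc1cc([C@H]2c3c(cc(OC)c(O)c3OC)C[C@@H](CO)[C@@H]2CO)cc(OC)c1O | target

Total step count: 12. Longest linear sequence: 9 steps (steps 1, 2, 3, 4, 5, 9, 10, 11, 12).

Steps most likely to fail

Step 9 (proposed new method). Several processes may divert it:
- Aryl bromide and α-bromo ester units of different molecules may couple directly and oligomerise.
- The C–Br bond α to the ester may be reduced before the radical meets the internal alkene.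
- Catalyst control at C1 may not override the trans preference of ring closure in the mismatched series, which would erode the enantiomeric purity of the 1,2-trans product; a crystallisation at 13 or 14 would then be needed.
- By design, only adduct radicals of one C2 configuration can reach 12, so at most half of the material is productive.

The fallback is the established lactone route and uses known chemistry throughout. It sets out from 2 and comes back at 15. Stobbe condensation of 2 with dimethyl succinate (NaOMe, MeOH, reflux) should give (E)-4-[4-(benzyloxy)-3,5-dimethoxyphenyl]-3-(methoxycarbonyl)but-3-enoic acid F1. Asymmetric hydrogenation with [Rh(cod)2]BF4 and a chiral bisphosphine (antipode chosen for the R acid) should give (R)-4-[4-(benzyloxy)-3,5-dimethoxyphenyl]-3-(methoxycarbonyl)butanoic acid F2, which fixes C3. Reduction of the ester beside the carboxylate with Ca(BH4)2, followed by acid-induced lactonisation, should give (R)-4-{[4-(benzyloxy)-3,5-dimethoxyphenyl]methyl}oxolan-2-one F3. Aldol addition of its lithium enolate (LiN(SiMe3)2, THF, −78 °C) to a second portion of 2 places the new substituent trans to the benzyl group and should give (3S,4R)-3-{[4-(benzyloxy)-3,5-dimethoxyphenyl](hydroxy)methyl}-4-{[4-(benzyloxy)-3,5-dimethoxyphenyl]methyl}oxolan-2-one F4 as a mixture of carbinol epimers. CF3CO2H in CH2Cl2 at 0 °C ionises the benzylic alcohol, and Friedel–Crafts alkylation of ring A closes C1–C8a with the aryl group trans to C2. This should give (1S,2R,3R)-7-(benzyloxy)-1-[4-(benzyloxy)-3,5-dimethoxyphenyl]-3-(hydroxymethyl)-6,8-dimethoxy-1,2,3,4-tetrahydronaphthalene-2-carboxylic acid γ-lactone (2,3-trans-fused) F5. LiAlH4 opens the lactone to [(1S,2R,3R)-7-(benzyloxy)-1-[4-(benzyloxy)-3,5-dimethoxyphenyl]-6,8-dimethoxy-1,2,3,4-tetrahydronaphthalene-2,3-diyl]dimethanol F6, and hydrogenolysis (H2, Pd/C) gives 15.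

Step 10. The equilibrium at C3 may not lie on the side of the 2,3-trans ester. The C8 methoxy group presses on a pseudo-equatorial C1 aryl group and so destabilises the all-equatorial half-chair, and an incomplete or adverse equilibration would leave a mixture of C3 epimers. The fallback replaces thermodynamic correction by separation of diastereomers; it sets out from 12 and comes back at 14. The C3 epimer mixture 12 is reduced directly with LiAlH4 (THF, 0 °C). The two diastereomeric primary alcohols, 14 and [(1S,2R,3S)-7-(benzyloxy)-1-[4-(benzyloxy)-3,5-dimethoxyphenyl]-2-[(benzyloxy)methyl]-6,8-dimethoxy-1,2,3,4-tetrahydronaphthalen-3-yl]methanol F8, are separated by chromatography on silica, and only 14 is carried into step 12.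

Step 5. A second bromination at the α-carbon and loss of HBr from the product towards cinnamate 5 may compete during halogenation of the enolate equivalent. The fallback introduces oxygen first and bromine by substitution under neutral conditions; it sets out from 6 and comes back at 8. The potassium enolate of 6 (KN(SiMe3)2, THF, −78 °C) is hydroxylated with 2-(phenylsulfonyl)-3-phenyloxaziridine to methyl 3-[4-(benzyloxy)-2-bromo-3,5-dimethoxyphenyl]-2-hydroxypropanoate F7. An Appel reaction (CBr4, PPh3, CH2Cl2, 0 °C) then replaces the hydroxyl group by bromine and gives 8.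

Further compounds  
F1 | step 9 | (E)-4-[4-(benzyloxy)-3,5-dimethoxyphenyl]-3-(methoxycarbonyl)but-3-enoic acid | COC(=O)/C(CC(=O)O)=C/c1cc(OC)c(OCc2ccccc2)c(OC)c1  
F2 | step 9 | (R)-4-[4-(benzyloxy)-3,5-dimethoxyphenyl]-3-(methoxycarbonyl)butanoic acid | OC(=O)C[C@@H](Cc1cc(OC)c(OCc2ccccc2)c(OC)c1)C(=O)OC  
F3 | step 9 | (R)-4-{[4-(benzyloxy)-3,5-dimethoxyphenyl]methyl}oxolan-2-one | COc1cc(C[C@H]2COC(=O)C2)cc(OC)c1OCc1ccccc1  
F4 | step 9 | (3S,4R)-3-{[4-(benzyloxy)-3,5-dimethoxyphenyl](hydroxy)methyl}-4-{[4-(benzyloxy)-3,5-dimethoxyphenyl]methyl}oxolan-2-one (carbinol epimers) | COc1cc(C(O)[C@H]2C(=O)OC[C@@H]2Cc2cc(OC)c(OCc3ccccc3)c(OC)c2)cc(OC)c1OCc1ccccc1  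
F5 | step 9 | (1S,2R,3R)-7-(benzyloxy)-1-[4-(benzyloxy)-3,5-dimethoxyphenyl]-3-(hydroxymethyl)-6,8-dimethoxy-1,2,3,4-tetrahydronaphthalene-2-carboxylic acid γ-lactone (2,3-trans-fused) | COc1cc([C@H]2c3c(cc(OC)c(OCc4ccccc4)c3OC)C[C@H]3COC(=O)[C@H]23)cc(OC)c1OCc1ccccc1  
F6 | step 9 | [(1S,2R,3R)-7-(benzyloxy)-1-[4-(benzyloxy)-3,5-dimethoxyphenyl]-6,8-dimethoxy-1,2,3,4-tetrahydronaphthalene-2,3-diyl]dimethanol | COc1cc([C@H]2c3c(cc(OC)c(OCc4ccccc4)c3OC)C[C@@H](CO)[C@@H]2CO)cc(OC)c1OCc1ccccc1  
F7 | step 5 | methyl 3-[4-(benzyloxy)-2-bromo-3,5-dimethoxyphenyl]-2-hydroxypropanoate (racemic) | COC(=O)C(O)Cc1cc(OC)c(OCc2ccccc2)c(OC)c1Br  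
F8 | step 10 | [(1S,2R,3S)-7-(benzyloxy)-1-[4-(benzyloxy)-3,5-dimethoxyphenyl]-2-[(benzyloxy)methyl]-6,8-dimethoxy-1,2,3,4-tetrahydronaphthalen-3-yl]methanol | OC[C@H]1Cc2cc(OC)c(OCc3ccccc3)c(OC)c2[C@H](c2cc(OC)c(OCc3ccccc3)c(OC)c2)[C@H]1COCc1ccccc1  
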